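Take percent of the free monomer charged as your unit, with one side product counted as two. Growth gains monomer in chains at a[free monomer], with a following [growing radical]. The side step loses it at k[free monomer][monomer in chains]. [Free monomer] stands in both rates, so it cancels from their ratio, a selectivity factor, and leaves a/(k[monomer in chains]). That ratio is one where monomer in chains stands at a/k, a level which I call the ceiling.

| flask | free monomer | initiator | radical scavenger | remark | time |
|---|---|---|---|---|---|
| grey | 0.050 M (fed, over 2.5 h) | 0.24 mM | 50 µM | run made earlier |  |
| north-east | 0.050 M (fed, over 2.5 h) | 0.12 mM | 50 µM |  | 20 h |
| south | 0.050 M | 0.12 mM | 50 µM | everything together at the start | 20 h |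

- grey (time / min: monomer in chains / %, side product / %, free monomer / %): 10.0: 0, 0, 7.4; 30.0: 7.4, 0.2, 13.0; 60.0: 20.9, 3.2, 15.5; 80.0: 29.7, 7.9, 15.1; 120: 42.5, 21.3, 16.0

(each reading ± 0.5 percentage points)

- a species is counted by the free monomer in it: one side product counts as two
- what may be going on: growing radical + radical scavenger -> ended chains; 2 growing radical -> dead chain; free monomer + initiating radical -> growing radical + monomer in chains; free monomer + monomer in chains -> side product; free monomer + growing radical -> monomer in chains + growing radical; initiator -> 2 initiating radical
- percentages count the whole charge, also what has not yet gone in
- no earlier run changes the charge of initiator; that part of a forecast is a guess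

1. the winner by share of monomer in chains in all that became monomer in chains or side product; "neither" if no more than 2 percentage points parts them (north-east / south / neither)
2. share of monomer in chains in all that became monomer in chains or side product, north-east
3. share of monomer in chains in all that became monomer in chains or side product, south

Each side product holds one unit taken from chains, so grey lost 6.7 percentage points from chains between 80.0 min and 120 min while growth made 20 points. Scaling gain over loss by the mean level reads a ceiling of 105%. The window from 60.0 min reads 120%. This ceiling, the level at which growth and loss balance, drifts down as initiator decays, though both are readings with scatter.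

Now turn the settings by hand. Initiator: if pairs of growing radicals end the chains, a goes as its square root, a guess that puts the two ceilings at 84.9% and 74.3%. Scavenger: it delays chains, as grey's 0% at 10.0 min shows, and I take the delay to double. Feed: chains against monomer reacted contain no [free monomer], so the feed acts through the drift. South's monomer lasts about 45.1 min, which with the delay centres it near 65.1 min, on the higher ceiling. North-east's centres near 120 min, on the lower.

With ceiling C, the end level E obeys E = C(1 − exp(−(charge + E)/(2C))). Iterating, I get 49.7% for south and 46.5% for north-east.

The forecast also names south, but its shares, 48% for south and 41% for north-east, are lower than mine: “South wins, though the margin depends on the radical decay and the √ guess.”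

The flask gives south, with 50.0% against 44.2% for north-east.

    growing radical + radical scavenger → ended chains (k = 1.57 × 10⁷ M⁻¹ s⁻¹)
    2 growing radical → dead chain (k = 5.00 × 10⁶ M⁻¹ s⁻¹)
    free monomer + initiating radical → growing radical + monomer in chains (k = 1.45 × 10⁵ M⁻¹ s⁻¹)
    free monomer + monomer in chains → side product (k = 0.00943 M⁻¹ s⁻¹)
    free monomer + growing radical → monomer in chains + growing radical, rate k5*[growing radical]*[free monomer] (k = 9730 M⁻¹ s⁻¹)
    initiator → 2 initiating radical (k = 1.23 × 10⁻⁴ s⁻¹)

At the end of north-east's feed, the constants put the ceiling at 64.5%, and monomer in chains stood at 41.1%. In north-east, of the 22.0% of free monomer still there, monomer in chains gained just 3.1 points. Take a neighbour of north-east with 3.0 × 10⁻⁴ M of initiator. Its ceiling scales from grey's to 117%, and the same iteration gives 57.3%. That flask ends with 56.6%.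

The numbers in the tables were generated by integration for substances that don't exist; noise was put on by code.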